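**Plan**
1. Retrosynthesis: after a C12=C13 → C13=C14 alkene shift and a silyl ether at C8, one operation cuts the spiro C6–O bond of the hydroxybutanolide together with C6–C14 and C7–C11. This gives the monocyclic alkynyl dienylbutenolide 26, which is cut at C12–C13 into alkenyl boronate 10 and iodobutenolide 25.
2. 25 is cut at C10–C11 (propiolate alkynylation, then hydrostannation/lactonisation), C8–C9 (ketone allylation), C5–C6 (alkyne formylation) and C4–C5 (acetate aldol). 10 is cut at C1–C2 (allylic alkylation) and C13=C14 (cross-metathesis).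
3. Forward ring order: butenolide (step 15); then in step 17 the hydroxybutanolide (C6–O) followed in the same flask by cyclopentane and cyclohexene together ([4+2]); step 18 moves the alkene and step 19 frees C8–OH.
4. Enabling feature: the spiro carbon C6 is both the γ-carbon of the hydroxybutanolide and the cyclohexene carbon between ring-fusion C7 and alkene carbon C14. O-attack of the C18 carboxyl on a C6≡C7 alkyne therefore leaves an exocyclic enol-lactone C6=C7, a 2π partner for the 2-acyl diene C11=C12–C13=C14 held by the fused butenolide three atoms (C8–C10) away.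
5. Stereochemistry: C1, C8, C5 and C10 come from four catalyst-controlled reactions (steps 4, 7, 12, 14). C11, C7 and C6 are relayed from C10 and the Z enol lactone in the cycloaddition. C12 comes from kinetic protonation to the cis-fused lactone.

Key step: step 17

Locants (cembranoid-type numbering): C1 = side-chain CH; C2–C3 = CH2CO2Me; C15–C17 = isopropenyl; C18(=O)–C4H2–C5H(OH)–C6 = hydroxybutanolide with spiro C6; C7 and C11 = ring-fusion CH; C8 = C(CH3)OH; C9 = CH2; C10 = OCH; C12 = CH–C20(=O); C13=C14 = ring alkene.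

Assumption: for each enantioselective catalyst the antipode that delivers the drawn stereocentre is meant; the sense of induction would be confirmed on the first run.

**Step 1**
Reactants: 1 methacrolein; 2 trimethyl phosphonoacetate
Product: 3 methyl (2E)-4-methylpenta-2,4-dienoate
Conditions: NaH, THF, 0 °C to rt
Reagents that add atoms: none
Why: Horner–Wadsworth–Emmons olefination of the enal with the stabilised phosphonate anion should give the E dienoate.

**Step 2**
Reactants: 3 methyl (2E)-4-methylpenta-2,4-dienoate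
Product: 4 (2E)-4-methylpenta-2,4-dien-1-ol
Conditions: DIBAL-H (2.2 equiv), CH2Cl2, −78 °C; Rochelle salt work-up
Reagents that add atoms: none
Why: Aluminium hydride 1,2-reduction of the ester to the allylic alcohol leaves the diene untouched.

**Step 3**
Reactants: 4 (2E)-4-methylpenta-2,4-dien-1-ol
Product: 5 methyl (2E)-4-methylpenta-2,4-dien-1-yl carbonate
Conditions: ClCO2Me, pyridine, CH2Cl2, 0 °C
Reagents that add atoms: methyl chloroformate, COC(=O)Cl
Why: O-acylation gives the linear allylic carbonate that iridium can ionise with loss of CO2 and methoxide.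

**Step 4**
Reactants: 5 methyl (2E)-4-methylpenta-2,4-dien-1-yl carbonate; 6 dimethyl malonate
Product: 7 dimethyl 2-[(3S)-2-methylpenta-1,4-dien-3-yl]propanedioate
Conditions: [Ir(cod)Cl]2 (2 mol %), BINOL-derived N,N-bis(1-phenylethyl)phosphoramidite (4 mol %), TBD (8 mol %), THF, rt
Reagents that add atoms: none
Why: Iridium-catalysed asymmetric allylic alkylation of a dienyl carbonate attacks the substituted allyl terminus, so the branched skipped diene should form and the phosphoramidite sets C1.

**Step 5**
Reactants: 7 dimethyl 2-[(3S)-2-methylpenta-1,4-dien-3-yl]propanedioate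
Product: 8 methyl (3R)-3-ethenyl-4-methylpent-4-enoate
Conditions: LiCl, H2O, DMSO, 150 °C
Reagents that add atoms: none
Why: Krapcho dealkoxycarbonylation removes one ester under neutral conditions; C1 is not α to a carbonyl and keeps its configuration (the descriptor changes only by CIP priority).

**Step 6**
Reactants: 8 methyl (3R)-3-ethenyl-4-methylpent-4-enoate; 9 vinylboronic acid pinacol ester
Product: 10 methyl (3R,4E)-3-(prop-1-en-2-yl)-5-(4,4,5,5-tetramethyl-1,3,2-dioxaborolan-2-yl)pent-4-enoate
Conditions: second-generation Ru benzylidene metathesis catalyst with H2IMes and chelating 2-isopropoxybenzylidene (5 mol %), CH2Cl2, 40 °C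
Reagents that add atoms: none
Why: Olefin cross-metathesis engages only the monosubstituted vinyl group (the 1,1-disubstituted isopropenyl is inert) and the bulky boronate should give the E alkene.

**Step 7**
Reactants: 11 4-(trimethylsilyl)but-3-yn-2-one; 12 2-allyl-1,3,2-dioxaborinane
Product: 13 (3S)-3-methyl-1-(trimethylsilyl)hex-5-en-1-yn-3-ol
Conditions: 3,3′-dibromo-BINOL (5 mol %), t-BuOH (2 equiv), PhMe, rt
Reagents that add atoms: none
Why: Chiral-diol-catalysed asymmetric allylboration of a ketone distinguishes the methyl and alkynyl flanks and sets the tertiary carbinol C8.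

**Step 8**
Reactants: 13 (3S)-3-methyl-1-(trimethylsilyl)hex-5-en-1-yn-3-ol
Product: 14 tert-butyldimethyl{[(3S)-3-methyl-1-(trimethylsilyl)hex-5-en-1-yn-3-yl]oxy}silane
Conditions: TBSOTf, 2,6-lutidine, CH2Cl2, 0 °C to rt
Reagents that add atoms: tert-butyldimethylsilyl triflate, CC(C)(C)[Si](C)(C)OS(=O)(=O)C(F)(F)F
Why: Silyl triflate silylation protects the hindered tertiary alcohol, which would otherwise ionise or transacylate in step 17.

**Step 9**
Reactants: 14 tert-butyldimethyl{[(3S)-3-methyl-1-(trimethylsilyl)hex-5-en-1-yn-3-yl]oxy}silane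
Product: 15 tert-butyl{[(3S)-3-methylhex-5-en-1-yn-3-yl]oxy}dimethylsilane
Conditions: K2CO3 (cat.), MeOH, rt
Reagents that add atoms: none
Why: Base-mediated protiodesilylation cleaves the C(sp)–Si bond selectively and leaves the tertiary silyl ether.

**Step 10**
Reactants: 15 tert-butyl{[(3S)-3-methylhex-5-en-1-yn-3-yl]oxy}dimethylsilane
Product: 16 (4S)-4-[(tert-butyldimethylsilyl)oxy]-4-methylhept-6-en-2-ynal
Conditions: n-BuLi, THF, −78 °C; DMF, −78 to 0 °C; inverse quench into aq. KH2PO4
Reagents that add atoms: N,N-dimethylformamide, CN(C)C=O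
Why: Formylation of the lithium acetylide with DMF introduces C5; the buffered inverse quench prevents amine addition to the ynal.

**Step 11**
Reactants: 17 tert-butyl acetate
Product: 18 1-tert-butoxy-1-(trimethylsilyloxy)ethene
Conditions: LDA, THF, −78 °C; TMSCl, −78 °C to rt; distillation
Reagents that add atoms: chlorotrimethylsilane, C[Si](C)(C)Cl
Why: O-silylation of the kinetic ester enolate gives the silyl ketene acetal needed for the aldol step.

**Step 12**
Reactants: 16 (4S)-4-[(tert-butyldimethylsilyl)oxy]-4-methylhept-6-en-2-ynal; 18 1-tert-butoxy-1-(trimethylsilyloxy)ethene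
Product: 19 tert-butyl (3S,6S)-6-[(tert-butyldimethylsilyl)oxy]-3-hydroxy-6-methylnon-8-en-4-ynoate
Conditions: Ti(IV)–binaphthyl Schiff-base/3,5-di-tert-butylsalicylate catalyst (5 mol %), Et2O, −10 °C; then 1 M HCl, THF, 0 °C
Reagents that add atoms: none
Why: Catalytic enantioselective Mukaiyama acetate aldol addition, for which ynals are favoured substrates, sets C5 under catalyst control (the remote C8 centre should not interfere).

**Step 13**
Reactants: 19 tert-butyl (3S,6S)-6-[(tert-butyldimethylsilyl)oxy]-3-hydroxy-6-methylnon-8-en-4-ynoate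
Product: 20 tert-butyl (3S,6S)-6-[(tert-butyldimethylsilyl)oxy]-3-hydroxy-6-methyl-8-oxooct-4-ynoate
Conditions: O3, CH2Cl2–MeOH, −78 °C (dye end-point); then PPh3
Reagents that add atoms: ozone, [O-][O+]=O
Why: Ozonolysis with reductive work-up cleaves the terminal alkene far faster than the hindered, oxygen-flanked alkyne and exposes C10 as the aldehyde.

**Step 14**
Reactants: 20 tert-butyl (3S,6S)-6-[(tert-butyldimethylsilyl)oxy]-3-hydroxy-6-methyl-8-oxooct-4-ynoate; 21 methyl propiolate
Product: 22 1-tert-butyl 11-methyl (3S,6S,8R)-6-[(tert-butyldimethylsilyl)oxy]-3,8-dihydroxy-6-methylundeca-4,9-diynedioate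
Conditions: Me2Zn (4 equiv), ProPhenol ligand (20 mol %), Ph3P=O (40 mol %), PhMe, 4 °C; aq. NH4Cl work-up
Reagents that add atoms: none
Why: Zinc–ProPhenol-catalysed alkynylation of the aldehyde with the propiolate sets C10 by catalyst control; the free C5–OH only consumes one extra equivalent of Me2Zn.

**Step 15**
Reactants: 22 1-tert-butyl 11-methyl (3S,6S,8R)-6-[(tert-butyldimethylsilyl)oxy]-3,8-dihydroxy-6-methylundeca-4,9-diynedioate
Product: 25 tert-butyl (3S,6S)-6-[(tert-butyldimethylsilyl)oxy]-3-hydroxy-7-[(2R)-4-iodo-5-oxo-2,5-dihydrofuran-2-yl]-6-methylhept-4-ynoate, via stannyl enoate 23 (not isolated), via stannylbutenolide 24 (not isolated)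
Conditions: Bu3SnH (1.1 equiv), Pd(PPh3)4 (2 mol %), THF, 0 °C; PPTS (cat.), rt; then I2, CH2Cl2, 0 °C
Reagents that add atoms: tributyltin hydride, CCCC[SnH](CCCC)CCCC (tin is carried only by 23 and 24); iodine, II
Why: Pd-catalysed syn-hydrostannation of the ynoate puts tin α and hydrogen β so the ester lies cis to the C10 carbinol and lactonises to the butenolide, and iododestannylation with retention gives the α-iodobutenolide; the second alkyne is flanked by a quaternary carbon and is not conjugated, so it should not react.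

**Step 16**
Reactants: 25 tert-butyl (3S,6S)-6-[(tert-butyldimethylsilyl)oxy]-3-hydroxy-7-[(2R)-4-iodo-5-oxo-2,5-dihydrofuran-2-yl]-6-methylhept-4-ynoate; 10 methyl (3R,4E)-3-(prop-1-en-2-yl)-5-(4,4,5,5-tetramethyl-1,3,2-dioxaborolan-2-yl)pent-4-enoate
Product: 26 tert-butyl (3S,6S)-6-[(tert-butyldimethylsilyl)oxy]-3-hydroxy-7-{(2R)-4-[(1E,3R)-5-methoxy-5-oxo-3-(prop-1-en-2-yl)pent-1-en-1-yl]-5-oxo-2,5-dihydrofuran-2-yl}-6-methylhept-4-ynoate
Conditions: PdCl2(dppf) (5 mol %), K3PO4 (3 M aq., 3 equiv), THF, degassed, 23 °C, dark, short reaction time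
Reagents that add atoms: none
Why: Suzuki–Miyaura sp2–sp2 coupling with retention of the E geometry joins the two halves and creates the 3-dienylbutenolide; mild base and short contact protect the γ-stereocentre C10.

**Step 17**
Reactants: 26 tert-butyl (3S,6S)-6-[(tert-butyldimethylsilyl)oxy]-3-hydroxy-7-{(2R)-4-[(1E,3R)-5-methoxy-5-oxo-3-(prop-1-en-2-yl)pent-1-en-1-yl]-5-oxo-2,5-dihydrofuran-2-yl}-6-methylhept-4-ynoate
Product: 28 tetracyclic spiro-bis-lactone with C12=C13 conjugated to the fused lactone and C8–OTBS (14-H on the face of H-7 and H-11; all other centres as in 30), via Z enol lactone 27 (not isolated)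
Conditions: [(2-biphenyl)di-tert-butylphosphine]Au(MeCN)SbF6 (5 mol %), PhMe (0.005 M), 23 °C; then 2,6-di-tert-butyl-4-methylpyridine (0.2 equiv), BHT, 120 °C, sealed
Reagents that add atoms: none
Why: Proposed new method: the cationic gold(I) centre activates the C6≡C7 alkyne, the carbonyl oxygen of the tert-butyl ester attacks C6 anti to gold (5-exo-dig; this is the C6–O bond of the hydroxybutanolide), the tert-butyl group leaves as isobutene and protodeauration gives the Z enol lactone 27, whose electron-rich exocyclic C6=C7 then adds on heating across the electron-poor 2-acyl diene C11=C12–C13=C14 of the dienylbutenolide in an intramolecular inverse-electron-demand Diels–Alder reaction. The closest known reaction types are the gold-catalysed cycloisomerisation of 4-alkynoic acids and of tert-butyl carbonates and esters to Z alkylidene heterocycles, the [4+2] addition of exocyclic enol ethers and enol esters to 2-carbonyl-1,3-dienes, and type-1 intramolecular Diels–Alder reactions through a three-atom tether; their union in one flask on such a substrate has no direct precedent. Ring closures: butanolide by 5-exo-dig O-attack, cyclopentane by the C7–C11 bond through the tether C8–C9–C10, cyclohexene by the C6–C14 bond of the same [4+2] event. Stereocentres: C11 is set by C10 because C7 can reach only the butenolide face that carries C9; C7 follows from the tether-endo transition state that the planar butenolide imposes (cis ring fusion, H-7 cis to H-11); C6 follows from the Z geometry through suprafacial addition (ring oxygen cis to C8, C5 trans); C14 is transient and is erased in step 18. The step needs 5-exo over 6-endo oxyauration (normal for 4-alkynoates and favoured by the quaternary C8), addition to the enol-lactone face syn to the small unprotected C5–OH (no other diastereomeric path is open once the tether fixes the face), and survival of the allylic C8–O bond and the β-hydroxyl, which the silyl ether at C8, the hindered pyridine buffer and high dilution are meant to secure.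

**Step 18**
Reactants: 28 tetracyclic spiro-bis-lactone with C12=C13 and C8–OTBS
Product: 29 8-O-tert-butyldimethylsilyl ether of 30 (C13=C14, 12-H cis to 11-H)
Conditions: LDA (6 equiv), THF–DMPU (10:1), −78 °C, 20 min; AcOH (12 equiv) in THF, −78 °C
Reagents that add atoms: none
Why: Kinetic deconjugation: excess LDA should first turn the hydroxybutanolide into its alkoxide–enolate dianion (whose oxygen can no longer leave from C6), then remove the γ-hydrogen at C14, and the extended enolate is protonated at the α-carbon C12 from the convex face, which gives the cis-fused lactone and moves the alkene to C13=C14.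

**Step 19**
Reactants: 29 8-O-tert-butyldimethylsilyl ether of 30
Product: 30 target CNP0148106.2
Conditions: HF·pyridine, pyridine, THF, 0 to 23 °C
Reagents that add atoms: none
Why: Fluoride-mediated cleavage of the tertiary silyl ether under mildly acidic conditions frees C8–OH without touching the base-sensitive β,γ-unsaturated lactone.

**Compound list**
1 | methacrolein (2-methylprop-2-enal) | C=C(C)C=O | starting material
2 | trimethyl phosphonoacetate | COC(=O)CP(=O)(OC)OC | starting material
3 | methyl (2E)-4-methylpenta-2,4-dienoate | C=C(C)/C=C/C(=O)OC | intermediate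
4 | (2E)-4-methylpenta-2,4-dien-1-ol | C=C(C)/C=C/CO | intermediate
5 | methyl (2E)-4-methylpenta-2,4-dien-1-yl carbonate | C=C(C)/C=C/COC(=O)OC | intermediate
6 | dimethyl malonate | COC(=O)CC(=O)OC | starting material
7 | dimethyl 2-[(3S)-2-methylpenta-1,4-dien-3-yl]propanedioate | C=C(C)[C@H](C(C(=O)OC)C(=O)OC)C=C | intermediate
8 | methyl (3R)-3-ethenyl-4-methylpent-4-enoate | C=C(C)[C@H](CC(=O)OC)C=C | intermediate
9 | 2-ethenyl-4,4,5,5-tetramethyl-1,3,2-dioxaborolane (vinylboronic acid pinacol ester) | C=CB1OC(C)(C)C(C)(C)O1 | starting material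
10 | methyl (3R,4E)-3-(prop-1-en-2-yl)-5-(4,4,5,5-tetramethyl-1,3,2-dioxaborolan-2-yl)pent-4-enoate | C=C(C)[C@H](CC(=O)OC)/C=C/B1OC(C)(C)C(C)(C)O1 | intermediate
11 | 4-(trimethylsilyl)but-3-yn-2-one | CC(=O)C#C[Si](C)(C)C | starting material
12 | 2-allyl-1,3,2-dioxaborinane | C=CCB1OCCCO1 | starting material
13 | (3S)-3-methyl-1-(trimethylsilyl)hex-5-en-1-yn-3-ol | C=CC[C@](C)(O)C#C[Si](C)(C)C | intermediate
14 | tert-butyldimethyl{[(3S)-3-methyl-1-(trimethylsilyl)hex-5-en-1-yn-3-yl]oxy}silane | C=CC[C@](C)(O[Si](C)(C)C(C)(C)C)C#C[Si](C)(C)C | intermediate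
15 | tert-butyl{[(3S)-3-methylhex-5-en-1-yn-3-yl]oxy}dimethylsilane | C=CC[C@](C)(O[Si](C)(C)C(C)(C)C)C#C | intermediate
16 | (4S)-4-[(tert-butyldimethylsilyl)oxy]-4-methylhept-6-en-2-ynal | C=CC[C@](C)(O[Si](C)(C)C(C)(C)C)C#CC=O | intermediate
17 | tert-butyl acetate | CC(=O)OC(C)(C)C | starting material
18 | 1-tert-butoxy-1-(trimethylsilyloxy)ethene | C=C(OC(C)(C)C)O[Si](C)(C)C | intermediate
19 | tert-butyl (3S,6S)-6-[(tert-butyldimethylsilyl)oxy]-3-hydroxy-6-methylnon-8-en-4-ynoate | CC(C)(C)OC(=O)C[C@H](O)C#C[C@](C)(CC=C)O[Si](C)(C)C(C)(C)C | intermediate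
20 | tert-butyl (3S,6S)-6-[(tert-butyldimethylsilyl)oxy]-3-hydroxy-6-methyl-8-oxooct-4-ynoate | CC(C)(C)OC(=O)C[C@H](O)C#C[C@](C)(CC=O)O[Si](C)(C)C(C)(C)C | intermediate
21 | methyl propiolate (methyl prop-2-ynoate) | C#CC(=O)OC | starting material
22 | 1-tert-butyl 11-methyl (3S,6S,8R)-6-[(tert-butyldimethylsilyl)oxy]-3,8-dihydroxy-6-methylundeca-4,9-diynedioate | CC(C)(C)OC(=O)C[C@H](O)C#C[C@](C)(C[C@@H](O)C#CC(=O)OC)O[Si](C)(C)C(C)(C)C | intermediate
23 | 1-tert-butyl 11-methyl (3S,6S,8R,9E)-6-[(tert-butyldimethylsilyl)oxy]-3,8-dihydroxy-6-methyl-10-(tributylstannyl)undec-9-en-4-ynedioate | CC(C)(C)OC(=O)C[C@H](O)C#C[C@](C)(C[C@@H](O)/C=C(/[Sn](CCCC)(CCCC)CCCC)C(=O)OC)O[Si](C)(C)C(C)(C)C | intermediate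
24 | tert-butyl (3S,6S)-6-[(tert-butyldimethylsilyl)oxy]-3-hydroxy-6-methyl-7-[(2R)-5-oxo-4-(tributylstannyl)-2,5-dihydrofuran-2-yl]hept-4-ynoate | CC(C)(C)OC(=O)C[C@H](O)C#C[C@](C)(C[C@H]1OC(=O)C([Sn](CCCC)(CCCC)CCCC)=C1)O[Si](C)(C)C(C)(C)C | intermediate
25 | tert-butyl (3S,6S)-6-[(tert-butyldimethylsilyl)oxy]-3-hydroxy-7-[(2R)-4-iodo-5-oxo-2,5-dihydrofuran-2-yl]-6-methylhept-4-ynoate | CC(C)(C)OC(=O)C[C@H](O)C#C[C@](C)(C[C@H]1OC(=O)C(I)=C1)O[Si](C)(C)C(C)(C)C | intermediate
26 | tert-butyl (3S,6S)-6-[(tert-butyldimethylsilyl)oxy]-3-hydroxy-7-{(2R)-4-[(1E,3R)-5-methoxy-5-oxo-3-(prop-1-en-2-yl)pent-1-en-1-yl]-5-oxo-2,5-dihydrofuran-2-yl}-6-methylhept-4-ynoate | CC(C)(C)OC(=O)C[C@H](O)C#C[C@](C)(C[C@H]1OC(=O)C(/C=C/[C@@H](CC(=O)OC)C(C)=C)=C1)O[Si](C)(C)C(C)(C)C | intermediate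
27 | Z enol lactone of 26: (3S)-3-hydroxy-5-oxooxolan-2-ylidene unit, ring O cis to C8 across C6=C7; rest as 26 | O=C1C[C@H](O)/C(=C/[C@](C)(C[C@H]2OC(=O)C(/C=C/[C@@H](CC(=O)OC)C(C)=C)=C2)O[Si](C)(C)C(C)(C)C)O1 | intermediate
28 | Diels–Alder adduct: tetracyclic spiro-bis-lactone with C12=C13, C8–OTBS, 14-H cis to H-7 and H-11 | C=C(C)[C@H](CC(=O)OC)[C@@H]1C=C2C(=O)O[C@@H]3C[C@](C)(O[Si](C)(C)C(C)(C)C)[C@@H]([C@H]23)[C@]12OC(=O)C[C@@H]2O | intermediate
29 | 8-O-tert-butyldimethylsilyl ether of 30 | C=C(C)[C@H](CC(=O)OC)C1=C[C@@H]2C(=O)O[C@@H]3C[C@](C)(O[Si](C)(C)C(C)(C)C)[C@@H]([C@H]23)[C@]12OC(=O)C[C@@H]2O | intermediate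
30 | CNP0148106.2: (1S,5S,6S,7R,8S,10R,11R,12S) spiro-hydroxybutanolide / cis-fused butanolide / cyclopentanol / cyclohexene methyl ester | C=C(C)[C@H](CC(=O)OC)C1=C[C@@H]2C(=O)O[C@@H]3C[C@](C)(O)[C@@H]([C@H]23)[C@]12OC(=O)C[C@@H]2O | target

**Step count**
Total steps: 19. Longest linear sequence: 12 steps (11 → 30 through steps 7–10 and 12–19). The boronate branch has 6 steps and the ketene acetal 1 step.

**Steps most likely to fail**

1. Step 17 (proposed new method). The processes at risk are ionisation of the allylic C8–O bond or dehydration of the β-hydroxy enol lactone before the cycloaddition, and a slow cycloaddition on the enol-lactone face that carries the C5 hydroxyl, which would leave time for dimerisation of the dienylbutenolide. The fallback uses known reactions in three separate operations, sets out from 26 and comes back at 28. The tert-butyl ester of 26 is cleaved with 85 % aq. H3PO4 in toluene to the hydroxy acid F1. AuCl (5 mol %) with K2CO3 (10 mol %) in MeCN at rt, the established cycloisomerisation of 4-alkynoic acids, should give the Z enol lactone 27, now isolated. 27 is then cyclised without heat or metal at 13–15 kbar in CH2Cl2 (pressure-promoted intramolecular Diels–Alder reaction) to 28.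

2. Step 18. The processes at risk are vinylogous β-elimination of the spiro-lactone carboxylate from the extended enolate (opening of the hydroxybutanolide) in competition with α-protonation, and incomplete removal of the hindered γ-hydrogen. The fallback sets out from 28 and comes back at 30. Soft enolisation with TBSOTf and Et3N (CH2Cl2, −78 °C) converts 28 into the neutral tris-silyl dienol ether F2 (silyl ketene acetal of the fused lactone with C13=C14 already in place, C5–OH silylated as well; any silyl ketene acetal formed at the spiro-lactone reverts in the next operation). HF·pyridine with pyridine in THF at −40 °C protonates the silyl ketene acetal at C12 and should give the bis-silyl ether F3. More HF·pyridine at rt removes both silyl ethers and gives 30.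

3. Step 16. The processes at risk are base-induced epimerisation at the γ-carbon C10 of the iodobutenolide through its 2-oxidofuran, and protodeboronation of 10 in aqueous base. The fallback sets out from 22 and 10 and comes back at 26. Step 15 is stopped before the iodine quench and the stannylbutenolide 24 is isolated. Boronate 10 is converted with I2 and NaOH (THF, 0 °C; iodo-deboronation with retention) into the alkenyl iodide F4. Base-free Stille coupling of 24 with F4 (Pd2(dba)3, AsPh3, copper(I) thiophene-2-carboxylate, NMP, rt) should give 26.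

**Further compounds**
F1 | step 17 | (3S,6S)-6-[(tert-butyldimethylsilyl)oxy]-3-hydroxy-7-{(2R)-4-[(1E,3R)-5-methoxy-5-oxo-3-(prop-1-en-2-yl)pent-1-en-1-yl]-5-oxo-2,5-dihydrofuran-2-yl}-6-methylhept-4-ynoic acid | OC(=O)C[C@H](O)C#C[C@](C)(C[C@H]1OC(=O)C(/C=C/[C@@H](CC(=O)OC)C(C)=C)=C1)O[Si](C)(C)C(C)(C)C
F2 | step 18 | tris-TBS dienol ether of 28 (C20 silyl ketene acetal C20=C12, C13=C14, C5–OTBS, C8–OTBS) | C=C(C)[C@H](CC(=O)OC)C1=CC2=C(O[Si](C)(C)C(C)(C)C)O[C@@H]3C[C@](C)(O[Si](C)(C)C(C)(C)C)[C@@H]([C@H]23)[C@]12OC(=O)C[C@@H]2O[Si](C)(C)C(C)(C)C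
F3 | step 18 | 5,8-bis-O-tert-butyldimethylsilyl ether of 30 | C=C(C)[C@H](CC(=O)OC)C1=C[C@@H]2C(=O)O[C@@H]3C[C@](C)(O[Si](C)(C)C(C)(C)C)[C@@H]([C@H]23)[C@]12OC(=O)C[C@@H]2O[Si](C)(C)C(C)(C)C
F4 | step 16 | methyl (3R,4E)-5-iodo-3-(prop-1-en-2-yl)pent-4-enoate | C=C(C)[C@H](CC(=O)OC)/C=C/I
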